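**Retrosynthetic overview**

1. Feature: ring B is a hexasubstituted arene, and its carbon bearing the ester oxygen of ring C (the seven-membered lactone) lies para to the ring oxygen of pyranone ring D and ortho to the diaryl ether oxygen. Without that one oxygen, ring B is the chromanone of 5-methylbenzene-1,2,3-triol and has a single aromatic C–H.
2. Last skeletal disconnection: the aryl–O(ester) bond of ring C, formed by oxidative C–H lactonisation of a 2-aryloxybenzoic acid (ring A hydroxyl as methyl ether, ring B hydroxyl as benzyl ether).
3. Diaryl ether: the phenoxide para to the chromanone carbonyl displaces fluoride from tert-butyl 2-fluoro-3-formyl-4-methoxy-6-methylbenzoate. The neighbouring hydroxyl is benzylated first, through the catechol dianion, so that no Smiles rearrangement of the new ether is possible.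
4. Fragments: ring D is annulated onto 5-methylbenzene-1,2,3-triol with 3-methylbut-2-enoic acid. Ring A comes from 3-fluoro-5-methylanisole by para bromination, ortho-lithiation/formylation and bromine–lithium exchange/Boc2O.
5. Ring order: D on B, then the A–B ether, then ring C; BCl3 removes both ethers at the end.

Key step: step 8

Assumption: 5-methylbenzene-1,2,3-triol and 3-fluoro-5-methylanisole are taken as purchasable. Positions on rings B and D follow chromanone numbering (O1, C2, C3, C4, C4a, C5 to C8, C8a). The target has no stereocentre, and the carbinol carbon of the transient amino alkoxides 11 to 13 is racemic and disappears on work-up.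

**Route**

Step 1
Reactants: 1 5-methylbenzene-1,2,3-triol; 2 3-methylbut-2-enoic acid
Product: 4 7,8-dihydroxy-2,2,5-trimethylchroman-4-one, via trihydroxyaryl enone 3 (not isolated)
Conditions: P2O5/MeSO3H (1:10 w/w), 70 °C; ice water
Reagents that add atoms: none
Why: Friedel–Crafts acylation by the activated acid can only go to the two equivalent free positions of 1 (ortho to the methyl group, ortho and para to hydroxyls), and the ortho hydroxyl of enone 3 then closes ring D by oxa-Michael addition, the standard chromanone annulation of polyphenols with 3-methylbut-2-enoic acid.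

Step 2
Reactants: 4 7,8-dihydroxy-2,2,5-trimethylchroman-4-one
Product: 6 8-(benzyloxy)-7-hydroxy-2,2,5-trimethylchroman-4-one, via disodium catecholate 5 (not isolated)
Conditions: NaH (2.1 equiv), DMSO, 20 °C, argon; BnBr (1.0 equiv); 1 M HCl
Reagents that add atoms: benzyl bromide, BrCc1ccccc1
Why: In the dianion the O8 phenoxide is not conjugated to the ketone and is the more basic and more nucleophilic oxygen, so one equivalent of benzyl bromide should alkylate there (Williamson etherification of a catechol dianion, as in the 3-O-alkylation of 3,4-dihydroxybenzaldehyde) and leave the O7 phenol free.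

Step 3
Reactants: 7 3-fluoro-5-methylanisole
Product: 8 2-bromo-1-fluoro-5-methoxy-3-methylbenzene
Conditions: N-bromosuccinimide, MeCN, 0 °C to rt
Reagents that add atoms: N-bromosuccinimide, O=C1CCC(=O)N1Br
Why: Electrophilic aromatic bromination of an anisole goes para to the methoxy group, here the position between fluorine and methyl.

Step 4
Reactants: 8 2-bromo-1-fluoro-5-methoxy-3-methylbenzene
Product: 10 3-bromo-2-fluoro-6-methoxy-4-methylbenzaldehyde, via aryllithium 9 (not isolated)
Conditions: LiN(i-Pr)2 (1.1 equiv), THF, −78 °C; DMF, −78 to 0 °C; 1 M HCl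
Reagents that add atoms: N,N-dimethylformamide, CN(C)C=O
Why: Directed ortho-metalation: the hydrogen flanked by fluorine and methoxy is the most acidic, the amide base does not exchange the bromide, and the aryllithium is formylated by DMF.

Step 5
Reactants: 10 3-bromo-2-fluoro-6-methoxy-4-methylbenzaldehyde
Product: 14 tert-butyl 2-fluoro-3-formyl-4-methoxy-6-methylbenzoate, via lithium amino alkoxide 11 (not isolated), via lithiated amino alkoxide 12 (not isolated), via ester amino alkoxide 13 (not isolated)
Conditions: LiN(Me)CH2CH2NMe2 (from the amine and n-BuLi, 1.1 equiv), THF, −78 °C; n-BuLi (1.1 equiv), −78 °C; Boc2O (2.5 equiv), −78 to −40 °C; 1 M HCl, 0 °C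
Reagents that add atoms: di-tert-butyl dicarbonate, CC(C)(C)OC(=O)OC(=O)OC(C)(C)C
Why: In situ protection of the aldehyde as its lithium α-amino alkoxide allows bromine–lithium exchange at −78 °C, the aryllithium is acylated by Boc2O to the tert-butyl ester, and acidic work-up returns the aldehyde.

Step 6
Reactants: 6 8-(benzyloxy)-7-hydroxy-2,2,5-trimethylchroman-4-one; 14 tert-butyl 2-fluoro-3-formyl-4-methoxy-6-methylbenzoate
Product: 16 tert-butyl 2-{[8-(benzyloxy)-2,2,5-trimethyl-4-oxochroman-7-yl]oxy}-3-formyl-4-methoxy-6-methylbenzoate, via cesium phenoxide 15 (not isolated)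
Conditions: Cs2CO3 (1.5 equiv), DMSO, 70 °C, argon
Reagents that add atoms: none
Why: Nucleophilic aromatic substitution (addition–elimination): the fluorine is ortho to both the formyl and the ester group, and with O8 already benzylated there is only one phenoxide and no free ortho hydroxyl that could start a Smiles rearrangement of the new ether.

Step 7
Reactants: 16 tert-butyl 2-{[8-(benzyloxy)-2,2,5-trimethyl-4-oxochroman-7-yl]oxy}-3-formyl-4-methoxy-6-methylbenzoate
Product: 17 2-{[8-(benzyloxy)-2,2,5-trimethyl-4-oxochroman-7-yl]oxy}-3-formyl-4-methoxy-6-methylbenzoic acid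
Conditions: CF3CO2H/CH2Cl2 (1:4), 0 °C to rt
Reagents that add atoms: none
Why: Acidolysis of the tert-butyl ester with loss of isobutene; the aryl benzyl and methyl ethers, the aldehyde and the ketone should be stable to dilute CF3CO2H at room temperature, and the carboxyl and formyl groups are meta to each other so no lactol can form.

Step 8
Reactants: 17 2-{[8-(benzyloxy)-2,2,5-trimethyl-4-oxochroman-7-yl]oxy}-3-formyl-4-methoxy-6-methylbenzoic acid
Product: 18 the protected depsidone, that is the target with the ring A hydroxyl as methyl ether and the ring B hydroxyl as benzyl ether, ring C closed between the ring A carboxyl oxygen and ring B C6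
Conditions: PhI(OCOCF3)2 (1.2 equiv), BF3·OEt2 (2.5 equiv), CH2Cl2, −40 to 0 °C, dark
Reagents that add atoms: none
Why: Proposed new method: the BF3-activated trivalent iodine reagent should take one electron from ring B, the more electron-rich arene (three oxygen donors, against two donors and two carbonyl groups on ring A); the carboxylate then adds to the radical cation at C6, the only ring B C–H, and a second one-electron oxidation with loss of the proton restores the arene and leaves the aryl–O(ester) bond. The closest known reaction type is the oxidative C–H lactonisation of biaryl-2-carboxylic acids to benzocoumarins with PhI(OCOCF3)2 or persulfate; it has not been shown for 2-aryloxybenzoic acids, where carboxyl attack at the ipso ether carbon followed by 1,5-aryl shift to an aryl salicylate is the documented course. Ring C closes as a seven-membered ring through the carboxyl oxygen onto an arene carbon (ring atoms O, C=O, two ring A carbons, ether O, C7, C6; formally 7-endo with respect to the C6–C7 bond of ring B), and the diaryl ether is already folded as in a depsidone, so no strained geometry is needed. No stereocentre is formed. The step needs attack at C6 rather than at ipso C7: C6 is para to the pyranone oxygen O1 and ortho to the ether oxygen, so it should carry the largest share of the positive charge, and it bears a hydrogen whose loss makes the addition irreversible, whereas the spiro adduct at C7 can only go on by expelling ring A as an aryloxy radical destabilised by its ortho formyl and ortho acyl groups and should therefore revert. The benzyl ether prevents phenol oxidation at O8, and working cold and in the dark avoids O–I homolysis to the aroyloxy radical that causes aryl migration.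

Step 9
Reactants: 18 the protected depsidone (ring A methyl ether, ring B benzyl ether)
Product: 19 CNP0271978.0, the depsidone with free hydroxyls on ring A (ortho to the formyl group) and on ring B (C8)
Conditions: BCl3 (6 equiv), pentamethylbenzene (3 equiv), CH2Cl2, −78 °C to rt; H2O
Reagents that add atoms: none
Why: Lewis acid ether cleavage: BCl3 removes the benzyl ether at low temperature with pentamethylbenzene as cation trap and, through chelation with the formyl oxygen, the methyl ether ortho to the formyl group; the lactone, the diaryl ether and the chromanone should survive, and a non-basic work-up avoids Smiles rearrangement of the free O8 phenol onto ring A.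

**Compound list**

1 | 5-methylbenzene-1,2,3-triol | Cc1cc(O)c(O)c(O)c1 | starting material
2 | 3-methylbut-2-enoic acid | CC(C)=CC(=O)O | starting material
3 | 3-methyl-1-(2,3,4-trihydroxy-6-methylphenyl)but-2-en-1-one | CC(C)=CC(=O)c1c(C)cc(O)c(O)c1O | intermediate
4 | 7,8-dihydroxy-2,2,5-trimethylchroman-4-one | CC1(C)CC(=O)c2c(C)cc(O)c(O)c2O1 | intermediate
5 | disodium 2,2,5-trimethyl-4-oxochromane-7,8-diolate | CC1(C)CC(=O)c2c(C)cc([O-])c([O-])c2O1.[Na+].[Na+] | intermediate
6 | 8-(benzyloxy)-7-hydroxy-2,2,5-trimethylchroman-4-one | CC1(C)CC(=O)c2c(C)cc(O)c(OCc3ccccc3)c2O1 | intermediate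
7 | 3-fluoro-5-methylanisole | COc1cc(C)cc(F)c1 | starting material
8 | 2-bromo-1-fluoro-5-methoxy-3-methylbenzene | COc1cc(C)c(Br)c(F)c1 | intermediate
9 | (3-bromo-2-fluoro-6-methoxy-4-methylphenyl)lithium | [Li]c1c(F)c(Br)c(C)cc1OC | intermediate
10 | 3-bromo-2-fluoro-6-methoxy-4-methylbenzaldehyde | COc1cc(C)c(Br)c(F)c1C=O | intermediate
11 | lithium (3-bromo-2-fluoro-6-methoxy-4-methylphenyl){[2-(dimethylamino)ethyl](methyl)amino}methanolate (racemic) | COc1cc(C)c(Br)c(F)c1C([O-])N(C)CCN(C)C.[Li+] | intermediate
12 | lithium {[2-(dimethylamino)ethyl](methyl)amino}(2-fluoro-3-lithio-6-methoxy-4-methylphenyl)methanolate (racemic) | COc1cc(C)c([Li])c(F)c1C([O-])N(C)CCN(C)C.[Li+] | intermediate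
13 | lithium [3-(tert-butoxycarbonyl)-2-fluoro-6-methoxy-4-methylphenyl]{[2-(dimethylamino)ethyl](methyl)amino}methanolate (racemic) | COc1cc(C)c(C(=O)OC(C)(C)C)c(F)c1C([O-])N(C)CCN(C)C.[Li+] | intermediate
14 | tert-butyl 2-fluoro-3-formyl-4-methoxy-6-methylbenzoate | COc1cc(C)c(C(=O)OC(C)(C)C)c(F)c1C=O | intermediate
15 | cesium 8-(benzyloxy)-2,2,5-trimethyl-4-oxochroman-7-olate | CC1(C)CC(=O)c2c(C)cc([O-])c(OCc3ccccc3)c2O1.[Cs+] | intermediate
16 | tert-butyl 2-{[8-(benzyloxy)-2,2,5-trimethyl-4-oxochroman-7-yl]oxy}-3-formyl-4-methoxy-6-methylbenzoate | COc1cc(C)c(C(=O)OC(C)(C)C)c(Oc2c(OCc3ccccc3)c3OC(C)(C)CC(=O)c3c(C)c2)c1C=O | intermediate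
17 | 2-{[8-(benzyloxy)-2,2,5-trimethyl-4-oxochroman-7-yl]oxy}-3-formyl-4-methoxy-6-methylbenzoic acid | COc1cc(C)c(C(=O)O)c(Oc2c(OCc3ccccc3)c3OC(C)(C)CC(=O)c3c(C)c2)c1C=O | intermediate
18 | protected depsidone: target with ring A hydroxyl as methyl ether and ring B hydroxyl as benzyl ether | COc1cc(C)c2c(c1C=O)Oc1c(OCc3ccccc3)c3OC(C)(C)CC(=O)c3c(C)c1OC2=O | intermediate
19 | CNP0271978.0 (depsidone: ring A with methyl, hydroxyl and formyl; seven-membered lactone ring C; ring B with methyl and hydroxyl; 2,2-dimethylpyran-4-one ring D) | Cc1cc(O)c(C=O)c2c1C(=O)Oc1c(C)c3c(c(O)c1O2)OC(C)(C)CC3=O | target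

**Step count**

Total: 9 steps. Longest linear sequence: 7 steps (steps 3, 4, 5, 6, 7, 8, 9); the ring B branch (steps 1, 2) joins at step 6.

**Steps most likely to fail**

Step 8 (the proposed new method). The carboxyl oxygen may add at the ipso ether carbon and trigger aryl migration instead of substituting at C6. Ring B may also resist oxidation once BF3 binds the chromanone carbonyl, and the chromanone methylene may be oxidised at its α-position. The fallback uses known chemistry and places a halogen at C6 before the ether is made. It sets out from 6: bromination with N-bromosuccinimide in MeCN at 0 °C should go to C6, the only free ring position and ortho to the free hydroxyl, and give 8-(benzyloxy)-6-bromo-7-hydroxy-2,2,5-trimethylchroman-4-one F1. Its cesium phenoxide displaces fluoride from 14 (Cs2CO3, DMSO, 90 °C; slower than step 6 because the phenoxide is flanked on both sides) to give tert-butyl 2-{[8-(benzyloxy)-6-bromo-2,2,5-trimethyl-4-oxochroman-7-yl]oxy}-3-formyl-4-methoxy-6-methylbenzoate F2. CF3CO2H in CH2Cl2 then frees 2-{[8-(benzyloxy)-6-bromo-2,2,5-trimethyl-4-oxochroman-7-yl]oxy}-3-formyl-4-methoxy-6-methylbenzoic acid F3. An intramolecular Ullmann-type O-arylation of the carboxylate (CuI, 1,10-phenanthroline, Cs2CO3, DMF, 110 °C), the reaction type that closes benzocoumarin lactones from 2'-halobiaryl-2-carboxylic acids, forms the aryl ester bond at the carbon that carried bromine and comes back to the route at 18.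

Step 6. Fluoride displacement at a carbon flanked by a formyl and a tert-butoxycarbonyl group may be slow, leaving time for base-mediated aldol condensation between the chromanone methylene and the aryl aldehyde. The fallback introduces the carboxyl group after the ether. It sets out from 6 and 10: the phenoxide of 6 displaces fluoride from the less hindered bromo fluoro aldehyde 10 (Cs2CO3, DMSO, 70 °C; fluorine ortho to formyl and to bromine) to give 2-{[8-(benzyloxy)-2,2,5-trimethyl-4-oxochroman-7-yl]oxy}-3-bromo-6-methoxy-4-methylbenzaldehyde F4. Palladium-catalysed hydroxycarbonylation of the aryl bromide (CO 5 bar, Pd(OAc)2, Xantphos, K2CO3, DMSO/H2O, 90 °C; then acidification) gives the acid and comes back to the route at 17, so that steps 5 and 7 are no longer needed.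

Step 2. Site selectivity in the alkylation of the catecholate dianion may be lost (benzylation at O7 or at both oxygens), and the dianion may be oxidised by traces of air. The fallback uses a protecting-group sequence. It sets out from 4: under monoanion conditions the more acidic O7 hydroxyl (para to the ketone) is capped with chloromethyl methyl ether (i-Pr2NEt, CH2Cl2, 0 °C) to give 8-hydroxy-7-(methoxymethoxy)-2,2,5-trimethylchroman-4-one F5. Benzylation of the remaining hydroxyl (BnBr, K2CO3, DMF) gives 8-(benzyloxy)-7-(methoxymethoxy)-2,2,5-trimethylchroman-4-one F6, and HCl in MeOH at 40 °C removes the acetal and comes back to the route at 6.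

**Further compounds**

F1 | step 8 | 8-(benzyloxy)-6-bromo-7-hydroxy-2,2,5-trimethylchroman-4-one | CC1(C)CC(=O)c2c(C)c(Br)c(O)c(OCc3ccccc3)c2O1
F2 | step 8 | tert-butyl 2-{[8-(benzyloxy)-6-bromo-2,2,5-trimethyl-4-oxochroman-7-yl]oxy}-3-formyl-4-methoxy-6-methylbenzoate | COc1cc(C)c(C(=O)OC(C)(C)C)c(Oc2c(Br)c(C)c3C(=O)CC(C)(C)Oc3c2OCc4ccccc4)c1C=O
F3 | step 8 | 2-{[8-(benzyloxy)-6-bromo-2,2,5-trimethyl-4-oxochroman-7-yl]oxy}-3-formyl-4-methoxy-6-methylbenzoic acid | COc1cc(C)c(C(=O)O)c(Oc2c(Br)c(C)c3C(=O)CC(C)(C)Oc3c2OCc4ccccc4)c1C=O
F4 | step 6 | 2-{[8-(benzyloxy)-2,2,5-trimethyl-4-oxochroman-7-yl]oxy}-3-bromo-6-methoxy-4-methylbenzaldehyde | COc1cc(C)c(Br)c(Oc2cc(C)c3C(=O)CC(C)(C)Oc3c2OCc4ccccc4)c1C=O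
F5 | step 2 | 8-hydroxy-7-(methoxymethoxy)-2,2,5-trimethylchroman-4-one | COCOc1cc(C)c2C(=O)CC(C)(C)Oc2c1O
F6 | step 2 | 8-(benzyloxy)-7-(methoxymethoxy)-2,2,5-trimethylchroman-4-one | COCOc1cc(C)c2C(=O)CC(C)(C)Oc2c1OCc3ccccc3
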